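In a closed flask the partner you charge can't vanish, so keep its books, and keep them through the fraction of substrate left, which the runs read.

| flask | substrate | partner | remark | time |
|---|---|---|---|---|
| east | 28 mM | 19 mM | run made earlier |  |
| west | 44 mM | 19 mM | run made earlier |  |
| south-east | 20 mM | 28 mM | run made earlier |  |
| flask | 20 mM | 19.0 mM |  | 6.0 h |

| run | time / h | substrate / % | single product / % |
|---|---|---|---|
| east | 0.667 | 36.5 | 0.4 |
| east | 1.33 | 35.6 | 0 |
| east | 2.00 | 35.9 | 0 |
| east | 3.00 | 36.0 | 0.3 |
| east | 4.00 | 36.5 | 0.2 |
| west | 0.333 | 58.0 | 4.0 |
| west | 0.833 | 58.9 | 0 |
| west | 1.50 | 58.4 | 0.2 |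
| west | 2.50 | 58.0 | 0 |
| west | 4.00 | 57.7 | 0 |
| south-east | 0.250 | 0.9 | 15.0 |
| south-east | 0.500 | 0.2 | 2.3 |
| south-east | 1.00 | 0.2 | 0.5 |
| south-east | 2.00 | 0 | 0 |
| south-east | 4.00 | 0 | 0 |

(scatter of a reading: 0.3 percentage points)



* how much substrate there is at 6.0 h, in percent of the substrate charged
* how much single product there is at 6.0 h, in percent of the substrate charged
* how much double product there is at 6.0 h, in percent of the substrate charged
* how much triple product there is at 6.0 h, in percent of the substrate charged

In the east run substrate stands flat at a mean of 36.1 %, and in the west run at 58.2 %, while in the south-east run, with 28 mM of partner, it ends at 0 %. I read those two stops as the end of the partner, the limiting reagent. Multiply the fraction of substrate consumed by charged [substrate] over charged [partner], and you get 0.942 for east and 0.968 for west. This figure falls by 0.107 per unit of charged [partner]/[substrate]. Extended to the flask's ratio of 0.950, that line gives 0.913, my estimate of the flask's take: substrate consumed per partner charged.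

Here is my ledger for the flask. Of 19.0 mM partner, 17.3 mM goes into first additions, leaving 13.3 % of the substrate. I book single product at nil, as it read 0 % at 2.00 h in the south-east run. The remaining 1.66 mM of partner I book as second additions, which makes 8.29 % double product and no triple product. That leaves 78.4 % of the substrate charged carrying one partner in something the runs don't read.

The forecast gives 15 % substrate, 0 % single product, 75 % double product and 10 % triple product, and it starts from the same reading of the stops: “The plateaus show the partner running out”. Its double product is higher than mine, so watch that entry.

The flask gives 13.4 % substrate, 0 % single product, 8.07 % double product and 0 % triple product, the double product lying 67 percentage points below the forecast.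

    substrate + partner → single product (k = 40.0 /M/min)
    partner + triple product → over-reaction product (k = 16.0 /M/min)
    partner + double product ⇌ triple product (K = 17.0 /M, k = 18.0 /M/min)
    partner + single product → double product (k = 4.90 /M/min)
    single product → decomposed reagent (k = 0.120 /min)

Decomposed reagent stands at 78.4 % at 6.00 h, with partner at 0 %. Now use the take on the same flask with 7.6 mM of partner: the line lifts it to 0.974, so you reckon 63.0 % of the substrate left. That neighbour holds 62.9 % substrate.

The data were computed on assumed constants; scatter was added.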